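(The constants used here are made up; the result is computed.)

Set the two first fates of the starting material against each other, ring closure and dimer formation, and read the shares from that contest.

in all of them: starting material 0.86 M; time 50 min
- dawn: temperature 70 °C
- spring: temperature 55 °C
- winter: temperature 40 °C
- summer: temperature 85 °C

    starting material → single ring (k1 = 0.0035 s⁻¹, Ea1 = 84.0 kJ mol⁻¹)
    2 starting material → open dimer (k2 = 0.0081 L mol⁻¹ s⁻¹, Ea2 = 65.0 kJ mol⁻¹)
    starting material + open dimer → open trimer (k3 = 0.0057 L mol⁻¹ s⁻¹, Ea3 = 60.0 kJ mol⁻¹)
    open dimer → ring dimer (k4 = 0.018 s⁻¹, Ea4 = 75.0 kJ mol⁻¹)
    starting material → decomposition product (k5 = 4.3 × 10⁻⁶ s⁻¹, Ea5 = 101 kJ mol⁻¹)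
    (constants at 40 °C)

- percentages count the starting material that a species holds: one open dimer or ring dimer counts as two
- percentages count the starting material that a species holds: one open trimer counts as three
- a step written with two of one species runs at k times the square of its concentration and takes two of it each time
- the constants hold at 40 °C; other temperatures follow from the activation energies

1. the flask with the highest share of single ring in all that became single ring or open dimer or open trimer or ring dimer ("all alike" if they lie within 1.5 percentage points) (dawn / spring / winter / summer / all alike)
2. share of single ring in all that became single ring or open dimer or open trimer or ring dimer, dawn
3. share of single ring in all that became single ring or open dimer or open trimer or ring dimer, spring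
4. share of single ring in all that became single ring or open dimer or open trimer or ring dimer, winter
5. share of single ring in all that became single ring or open dimer or open trimer or ring dimer, summer

In winter, at 40 °C, the number to put on the board is 3.98: the rivalry number a, the rate at which dimer formation uses starting material at the start over the rate at which ring closure uses it.

In the first instants of the winter flask, dimer formation therefore takes 79.9 % of what is consumed, and open dimer appears. In the middle dimer formation, which goes with the square of [starting material], loses ground: in winter the two rates are level at 0.216 M, and below that ring closure leads. Meanwhile open dimer closes to ring dimer with a life of 0.926 min in winter, or it meets starting material. At the charge that meeting runs at 27.2 % of the closing pace, and it slows as [starting material] falls. Each meeting takes starting material from ring closure, so I expect my figures to read high.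

Towards the end, the winter time of 50 min is ten times the ring-closure life of 4.76 min, so I reckon down to zero [starting material]. Decomposition runs at 0.123 % of the ring-closure pace in winter, hardly any, and I drop it.

Dropping the open trimer as well, I sum the part of each portion of starting material that closes to single ring, and the share comes to ln(1 + a)/a. That is 40.3 % for winter. For summer the starting ratio gives a = 1.59, lower than winter's, as 84.0 kJ mol⁻¹ against 65.0 kJ mol⁻¹ leads one to expect, and the share is 59.8 %. Summer's share stands above winter's, so of these two flasks I take summer as my answer, and I stop there, with dawn, spring and the trimer correction unreckoned.

The forecast also names summer, with 53.1 % for dawn, 46.4 % for spring, 39.3 % for winter and 59.2 % for summer, on the ground that “Ring closure has the highest activation energy among the productive steps”. Its winter and summer figures stand below my bare ones.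

The flasks give summer as the highest, with 53.1 % for dawn, 46.4 % for spring, 39.3 % for winter and 59.3 % for summer. At 50.0 min the open trimer of the winter flask holds 8.07 % of the charge, and winter's share lies 1 percentage point below my bare figure. Now take the neighbour of summer charged with 2.1 M: a scales with the charge, so it becomes 3.89, close to winter's 3.98, and the bare share is 40.8 %. That neighbour, at 85 °C, ends with a share of 39.7 %.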